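**Plan**
- Late-stage cuts: C2–Br goes back to C2–H (through C2–B), N1–H to N1–Ts, C2=C3 to the indoline CH2–CH2, and C4–Br and C6–Br to C4–SiMe3 and C6–SiMe3.
- Core cut: C3a–C7a, C4–C5 and C6–C7 are broken together. This opens both rings to an N-ethynyl sulfonamide 1,6-diyne (C7≡C7a–N1–C2–C3–C3a≡C4–Si) and ethynyltrimethylsilane (C5≡C6–Si).
- Enabling feature: the benzene ring is substituted only at C4 and C6, 1,3 to each other, with C5 and C7 as CH. N1–C2–C3 of the five-membered ring is a three-atom bridge from C7a to C3a. This is the pattern left when a mono-capped 1,6-diyne takes up a terminal alkyne in the meta sense.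
- Forward order: N1–C2 by Mitsunobu alkylation, then N1–C7a by dichlorovinylation and elimination. One cyclotrimerisation follows, closing the five-membered ring first (in the metallacycle) and the benzene ring second. Bromine then replaces silicon, the indoline is aromatised and deprotected, and C2 is brominated last through boron.
- Stereochemistry: the target has no stereocentre. The E geometry of the dichlorovinyl amide is transient and disappears on elimination.

Key step: step 5

Assumption: the two aryl silanes of the cyclotrimerisation product are taken to react with bromine at similar rates. Both monobromides are therefore listed as transient species, and they converge on the same dibromide.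

Step 1
Reactants: 1 4-(trimethylsilyl)but-3-yn-1-ol; 2 tert-butyl [(4-methylphenyl)sulfonyl]carbamate (TsNHBoc)
Product: 3 tert-butyl N-tosyl-N-[4-(trimethylsilyl)but-3-yn-1-yl]carbamate
Conditions: PPh3, DIAD, THF, 0 °C → rt
Reagents that add atoms: none
Why: Mitsunobu reaction: the acidic N–H of the N-Boc sulfonamide is a standard pronucleophile for primary alcohols, the Boc group rules out double alkylation, and the neutral conditions avoid the E2 loss that a homopropargylic sulfonate would risk under base.

Step 2
Reactants: 3 tert-butyl N-tosyl-N-[4-(trimethylsilyl)but-3-yn-1-yl]carbamate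
Product: 4 4-methyl-N-[4-(trimethylsilyl)but-3-yn-1-yl]benzenesulfonamide
Conditions: TFA, CH2Cl2, 0 °C → rt
Reagents that add atoms: none
Why: Acidolytic Boc cleavage (loss of the tert-butyl cation, then decarboxylation) is fast on an N-sulfonyl carbamate, while the sulfonamide and the alkynyl–SiMe3 bond are inert to TFA at room temperature.

Step 3
Reactants: 4 4-methyl-N-[4-(trimethylsilyl)but-3-yn-1-yl]benzenesulfonamide; 5 trichloroethylene
Product: 6 (E)-N-(1,2-dichlorovinyl)-4-methyl-N-[4-(trimethylsilyl)but-3-yn-1-yl]benzenesulfonamide
Conditions: Cs2CO3 (1.5 equiv), 5 (1.2 equiv), dry DMF, 50 °C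
Reagents that add atoms: none
Why: Known dichlorovinylation of secondary sulfonamides: Cs2CO3 dehydrochlorinates 5 to dichloroacetylene in the flask, the sulfonamide anion adds to it and anti protonation gives the E-1,2-dichloroenamide, and exclusion of water and alcohols keeps the carbonate from cleaving the alkynyl silane.

Step 4
Reactants: 6 (E)-N-(1,2-dichlorovinyl)-4-methyl-N-[4-(trimethylsilyl)but-3-yn-1-yl]benzenesulfonamide
Product: 9 N-ethynyl-4-methyl-N-[4-(trimethylsilyl)but-3-yn-1-yl]benzenesulfonamide, via chloroynamide 7 (not isolated), via lithium acetylide 8 (not isolated)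
Conditions: PhLi (2.2 equiv), THF, −78 °C; then H2O
Reagents that add atoms: none
Why: Known conversion of 1,2-dichloroenamides into terminal ynamides: the first PhLi removes the vinyl proton and chloride leaves (β-elimination) to give 7, the second effects chlorine–lithium exchange to 8, and water protonates the acetylide, while the tosyl group and the C-silyl alkyne are untouched at −78 °C and no fluoride or alkoxide step is needed that would strip the silyl cap.

Step 5
Reactants: 9 N-ethynyl-4-methyl-N-[4-(trimethylsilyl)but-3-yn-1-yl]benzenesulfonamide; 10 ethynyltrimethylsilane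
Product: 11 1-tosyl-4,6-bis(trimethylsilyl)indoline
Conditions: Cp*RuCl(cod) (5 mol%), 10 (5 equiv), ClCH2CH2Cl, rt, 9 added slowly by syringe pump
Reagents that add atoms: none
Why: Loss of cod frees a Cp*RuCl fragment of divalent ruthenium that binds both alkynes of 9 and couples them oxidatively at their inner carbons, which forms C3a–C7a in a bicyclic ruthenacyclopentadiene, after which 10 inserts and reductive elimination completes C4–C5 and C6–C7. The closest known reaction type is the crossed (2+2+2) cyclotrimerisation of N-sulfonyl ynamide 1,6-diynes with terminal alkynes to indolines, together with the Cp*RuCl-catalysed union of mono-capped 1,6-diynes and terminal alkynes. The five-membered ring N1–C2–C3–C3a–C7a closes by the intramolecular oxidative cyclisation, which the three-atom tether makes faster than any intermolecular coupling, and the benzene ring closes by alkyne insertion into the metallacycle followed by reductive elimination. No stereocentre is created. The step needs chemoselectivity for cross- over self-trimerisation, which is secured by an excess of the bulky 10 (reluctant to trimerise with itself) and by keeping 9 dilute through slow addition. It also needs regioselectivity, which the SiMe3 cap on C4 secures: the alkyne enters with its CH end towards the silylated C4 and its own SiMe3 next to the unsubstituted C7, so the two silyl groups end up 1,3 (C4 and C6) rather than 1,2 (C4 and C5).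

Step 6
Reactants: 11 1-tosyl-4,6-bis(trimethylsilyl)indoline
Product: 14 4,6-dibromo-1-tosylindoline, via 6-bromo-4-silyl indoline 12 (not isolated), via 4-bromo-6-silyl indoline 13 (not isolated)
Conditions: Br2 (2.2 equiv), 2,6-di-tert-butylpyridine (0.2 equiv), CH2Cl2, 0 °C → rt, dark
Reagents that add atoms: bromine, BrBr
Why: Electrophilic ipso-bromodesilylation of aryl–SiMe3 bonds: attack at C4 and C6 gives β-silyl-stabilised arenium ions that lose Me3SiBr, whereas the C–H sites favoured by the weakly donating sulfonamide nitrogen are buried (C5 between two large groups, C7 between N-Ts and the C6 substituent), and the hindered pyridine traps stray HBr that would otherwise cause protodesilylation.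

Step 7
Reactants: 14 4,6-dibromo-1-tosylindoline
Product: 15 4,6-dibromo-1-tosyl-1H-indole
Conditions: DDQ (2.5 equiv), PhCl, 130 °C
Reagents that add atoms: none
Why: Quinone dehydrogenation of an N-acceptor-substituted indoline (hydride abstraction from the C2–C3 bridge, then proton loss) is driven by aromatisation to the indole, the high temperature makes up for the electron-poor ring, and aryl bromides and the sulfonamide are inert to DDQ.

Step 8
Reactants: 15 4,6-dibromo-1-tosyl-1H-indole
Product: 16 4,6-dibromo-1H-indole
Conditions: KOH, THF/MeOH, 50 °C; then dilute HCl to neutrality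
Reagents that add atoms: none
Why: Nucleophilic N-desulfonylation: hydroxide attacks sulfur because the indolide, further stabilised by two bromines, is a good leaving group (the reason the tosyl group is removed only after aromatisation), and aryl bromides do not react with KOH at this temperature.

Step 9
Reactants: 16 4,6-dibromo-1H-indole
Product: 18 2,4,6-tribromo-1H-indole, via 2-boryl indole 17 (not isolated)
Conditions: [Ir(OMe)(cod)]2 (1.5 mol%), dtbpy (3 mol%), B2pin2 (1.0 equiv), THF, 60 °C; evaporate; CuBr2 (3 equiv), MeOH/H2O 1:1, 80 °C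
Reagents that add atoms: bis(pinacolato)diboron, CC1(C)OB(OC1(C)C)B1OC(C)(C)C(C)(C)O1 (boron of 17); CuBr2, [Cu+2].[Br-].[Br-] (bromine at C2 of 18)
Why: Iridium-catalysed C–H borylation of N–H indoles goes to C2, and here C3 (peri to C4–Br), C5 (between two bromines) and C7 (next to C6–Br) are also sterically closed, while the copper-mediated bromodeboronation that follows runs by boron-to-copper transmetalation and C–Br bond-forming elimination and so places bromine exactly where boron stood, with the existing C–Br bonds tolerated in both stages.

**Compound list**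
1 | 4-(trimethylsilyl)but-3-yn-1-ol | C[Si](C)(C)C#CCCO | starting material
2 | tert-butyl [(4-methylphenyl)sulfonyl]carbamate | Cc1ccc(cc1)S(=O)(=O)NC(=O)OC(C)(C)C | starting material
3 | tert-butyl N-tosyl-N-[4-(trimethylsilyl)but-3-yn-1-yl]carbamate | Cc1ccc(cc1)S(=O)(=O)N(CCC#C[Si](C)(C)C)C(=O)OC(C)(C)C | intermediate
4 | 4-methyl-N-[4-(trimethylsilyl)but-3-yn-1-yl]benzenesulfonamide | Cc1ccc(cc1)S(=O)(=O)NCCC#C[Si](C)(C)C | intermediate
5 | trichloroethylene | ClC=C(Cl)Cl | starting material
6 | (E)-N-(1,2-dichlorovinyl)-4-methyl-N-[4-(trimethylsilyl)but-3-yn-1-yl]benzenesulfonamide | Cl/C=C(/Cl)N(CCC#C[Si](C)(C)C)S(=O)(=O)c1ccc(C)cc1 | intermediate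
7 | N-(chloroethynyl)-4-methyl-N-[4-(trimethylsilyl)but-3-yn-1-yl]benzenesulfonamide | ClC#CN(CCC#C[Si](C)(C)C)S(=O)(=O)c1ccc(C)cc1 | intermediate
8 | N-(lithioethynyl)-4-methyl-N-[4-(trimethylsilyl)but-3-yn-1-yl]benzenesulfonamide | [Li]C#CN(CCC#C[Si](C)(C)C)S(=O)(=O)c1ccc(C)cc1 | intermediate
9 | N-ethynyl-4-methyl-N-[4-(trimethylsilyl)but-3-yn-1-yl]benzenesulfonamide | C#CN(CCC#C[Si](C)(C)C)S(=O)(=O)c1ccc(C)cc1 | intermediate
10 | ethynyltrimethylsilane | C#C[Si](C)(C)C | starting material
11 | 1-tosyl-4,6-bis(trimethylsilyl)indoline | Cc1ccc(cc1)S(=O)(=O)N1CCc2c([Si](C)(C)C)cc([Si](C)(C)C)cc21 | intermediate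
12 | 6-bromo-1-tosyl-4-(trimethylsilyl)indoline | Cc1ccc(cc1)S(=O)(=O)N1CCc2c([Si](C)(C)C)cc(Br)cc21 | intermediate
13 | 4-bromo-1-tosyl-6-(trimethylsilyl)indoline | Cc1ccc(cc1)S(=O)(=O)N1CCc2c(Br)cc([Si](C)(C)C)cc21 | intermediate
14 | 4,6-dibromo-1-tosylindoline | Cc1ccc(cc1)S(=O)(=O)N1CCc2c(Br)cc(Br)cc21 | intermediate
15 | 4,6-dibromo-1-tosyl-1H-indole | Cc1ccc(cc1)S(=O)(=O)n1ccc2c(Br)cc(Br)cc21 | intermediate
16 | 4,6-dibromo-1H-indole | Brc1cc(Br)c2cc[nH]c2c1 | intermediate
17 | 4,6-dibromo-2-(4,4,5,5-tetramethyl-1,3,2-dioxaborolan-2-yl)-1H-indole | CC1(C)OB(OC1(C)C)c1cc2c(Br)cc(Br)cc2[nH]1 | intermediate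
18 | 2,4,6-tribromo-1H-indole | Brc1cc(Br)c2cc(Br)[nH]c2c1 | target

Total step count: 9. Longest linear sequence: 9 steps (1 → 18). Compounds 2, 5 and 10 enter as purchased materials.

**Steps most likely to fail**

**Step 6.** Once the first bromine has deactivated the ring, ipso attack at the remaining silane may be overtaken by bromination of the nitrogen-activated C5–H or C7–H. Protodesilylation by HBr could also erase a placeholder. The fallback sets out from 11 and returns at 14, and it replaces the electrophilic halogenation by a boron relay.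
- BBr3 in CH2Cl2 exchanges both aryl–SiMe3 bonds and leaves undirected C–H bonds alone, giving 4,6-bis(dibromoboryl)-1-tosylindoline F1.
- Pinacol and Et3N convert this into 4,6-bis(4,4,5,5-tetramethyl-1,3,2-dioxaborolan-2-yl)-1-tosylindoline F2.
- CuBr2 in MeOH/H2O at 80 °C then turns both C–B bonds into C–Br bonds by transmetalation, independent of ring directing effects, and delivers 14.

**Step 9.** The C2 boronate may protodeboronate in hot aqueous methanol. CuBr2 may also act as an electrophilic brominating agent at C3, and the 2-bromoindole may degrade as acid builds up. The fallback sets out from 15 and returns at 18, using the tosyl group as a directing group before it is removed.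
- LiN(iPr)2 in THF at −78 °C is an amide base, so no bromine–lithium exchange occurs. It deprotonates C2 next to the sulfonyl group to give 4,6-dibromo-2-lithio-1-tosylindole F3.
- 1,2-Dibromo-1,1,2,2-tetrachloroethane transfers electrophilic bromine to give 2,4,6-tribromo-1-tosyl-1H-indole F4.
- KOH in THF/MeOH, as in step 8, frees 18.

**Step 5.** Uptake of the bulky silyl alkyne may be slow enough for self-trimerisation of 9 to take over. Regiocontrol may also erode towards the 4,5-disilyl arrangement. The fallback sets out from 9 and returns at 12. It keeps the same ring-forming event but removes the regiochemical question.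
- Compound 9 is cyclotrimerised with acetylene (1 atm, Cp*RuCl(cod), ClCH2CH2Cl, rt). Acetylene is small and symmetrical, and the product is 1-tosyl-4-(trimethylsilyl)indoline F5.
- In F5, C6 is the only ring C–H without an ortho neighbour. C5 lies next to SiMe3, C7 lies next to N-Ts, and every tolyl C–H is ortho to a substituent.
- Sterically governed borylation with [Ir(OMe)(cod)]2, dtbpy and B2pin2 should therefore give 6-(4,4,5,5-tetramethyl-1,3,2-dioxaborolan-2-yl)-1-tosyl-4-(trimethylsilyl)indoline F6.
- CuBr2 in MeOH/H2O converts F6 into 12. This re-enters step 6 and needs only one equivalent of Br2 to reach 14.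

**Further compounds**
F1 | step 6 | 4,6-bis(dibromoboryl)-1-tosylindoline | Cc1ccc(cc1)S(=O)(=O)N1CCc2c(B(Br)Br)cc(B(Br)Br)cc21
F2 | step 6 | 4,6-bis(4,4,5,5-tetramethyl-1,3,2-dioxaborolan-2-yl)-1-tosylindoline | Cc1ccc(cc1)S(=O)(=O)N1CCc2c(B3OC(C)(C)C(C)(C)O3)cc(B3OC(C)(C)C(C)(C)O3)cc21
F3 | step 9 | 4,6-dibromo-2-lithio-1-tosylindole | [Li]c1cc2c(Br)cc(Br)cc2n1S(=O)(=O)c1ccc(C)cc1
F4 | step 9 | 2,4,6-tribromo-1-tosyl-1H-indole | Cc1ccc(cc1)S(=O)(=O)n1c(Br)cc2c(Br)cc(Br)cc21
F5 | step 5 | 1-tosyl-4-(trimethylsilyl)indoline | Cc1ccc(cc1)S(=O)(=O)N1CCc2c([Si](C)(C)C)cccc21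
F6 | step 5 | 6-(4,4,5,5-tetramethyl-1,3,2-dioxaborolan-2-yl)-1-tosyl-4-(trimethylsilyl)indoline | Cc1ccc(cc1)S(=O)(=O)N1CCc2c([Si](C)(C)C)cc(B3OC(C)(C)C(C)(C)O3)cc21
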